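**Retrosynthetic overview**
1. Ring A of the target is the oxolane O1–C2(aryl)–C3(CH2OH)–C4[CH(OH)aryl]–C5H2 with all three substituents cis. The bond from the aryl carbon to C2 is cut back to a C2–H bond and an aryl iodide (amide-directed C(sp3)–H arylation).
2. Enabling feature: the CH2OH carbon on C3 is β to the O-bound C2–H2. Raised to an 8-aminoquinoline carboxamide, it carries divalent palladium to the C2–H on its own face of ring A through a five-membered palladacycle. The only other β-hydrogen (C4–H) is tertiary and trans, so the aryl group must enter cis to the C3 and C4 arms.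
3. With both side-arm carbons (on C3 and C4) at the carboxyl level, the core is the meso cis-oxolane-3,4-dicarboxylic anhydride (from furan-3,4-dicarboxylic acid), desymmetrised by alkaloid-mediated methanolysis.
4. After arylation the amide arm is reduced and closes a temporary γ-lactone (ring B) onto the C4 arm. A second aryl unit opens ring B to an aryl ketone, a catalyst-controlled reduction sets the carbinol centre, and desilylation ends the route.
5. Ring order: ring A (furan hydrogenation) first, then the temporary anhydride ring, then the temporary lactone ring B; no ring of the target is closed late.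

Key step: step 6

Abbreviation: Ar = 3-methoxy-4-[tri(propan-2-yl)silyloxy]phenyl.
Assumption: quinine is taken to open the anhydride carbonyl that leads to the (3R,4S) hemiester 4, by analogy with carbocyclic cis-fused anhydrides; its pseudo-enantiomer quinidine gives the mirror-image hemiester, so the sense is fixed by the choice of alkaloid.

Step 1
Reactants: 1 furan-3,4-dicarboxylic acid
Product: 2 cis-oxolane-3,4-dicarboxylic acid (meso)
Conditions: H2 (10 bar), 5% Rh/C, H2O, 50 °C
Reagents that add atoms: none
Why: Heterogeneous hydrogenation of the furan should deliver all four hydrogens from the catalyst surface to one face and leave the two carboxyl groups cis; any trans acid is removed in step 2, where only the cis acid closes the bicyclic anhydride.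

Step 2
Reactants: 2 cis-oxolane-3,4-dicarboxylic acid
Product: 3 cis-3a,4,6,6a-tetrahydrofuro[3,4-c]furan-1,3-dione (3,7-dioxabicyclo[3.3.0]octane-2,4-dione; meso)
Conditions: Ac2O, 120 °C; evaporation
Reagents that add atoms: none
Why: Cyclodehydration with acetic anhydride should close the cis-fused five-membered anhydride, which only the cis diacid can form.

Step 3
Reactants: 3 meso anhydride
Product: 4 (3R,4S)-4-(methoxycarbonyl)oxolane-3-carboxylic acid
Conditions: quinine (1.1 equiv), MeOH (3 equiv), toluene, −55 °C; aq. HCl wash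
Reagents that add atoms: methanol, CO
Why: Alkaloid-mediated enantioselective alcoholysis of a meso anhydride (general-base activation of methanol by the quinuclidine nitrogen) should open one of the two enantiotopic carbonyls and fix the absolute configuration of both ring stereocentres in one desymmetrisation.

Step 4
Reactants: 4 (3R,4S)-4-(methoxycarbonyl)oxolane-3-carboxylic acid; 5 quinolin-8-amine (8-aminoquinoline)
Product: 6 methyl (3S,4R)-4-(quinolin-8-ylcarbamoyl)oxolane-3-carboxylate
Conditions: DCC, HOBt, CH2Cl2, 0 °C to rt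
Reagents that add atoms: none
Why: Carbodiimide/HOBt amide coupling acylates the weakly nucleophilic aromatic amine without the ketene pathway of an acid chloride, so the cis arrangement at the α-carbon should be kept.

Step 5
Reactants: 7 4-iodo-2-methoxyphenol
Product: 8 (4-iodo-2-methoxyphenoxy)tri(propan-2-yl)silane (Ar–I)
Conditions: iPr3SiCl, imidazole, DMF, rt
Reagents that add atoms: chlorotri(propan-2-yl)silane, CC(C)[Si](Cl)(C(C)C)C(C)C
Why: Imidazole-promoted silylation of the phenol gives a fluoride-labile ether that should tolerate the palladium step, the organolithium and the hydride reagents.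

Step 6
Reactants: 6 methyl (3S,4R)-4-(quinolin-8-ylcarbamoyl)oxolane-3-carboxylate; 8 Ar–I
Product: 9 methyl (3S,4R,5S)-5-Ar-4-(quinolin-8-ylcarbamoyl)oxolane-3-carboxylate (all-cis)
Conditions: Pd(OAc)2 (10 mol%), AgOAc (2 equiv), (BnO)2PO2H (20 mol%), 8 (3 equiv), toluene, 110 °C
Reagents that add atoms: none
Why: The deprotonated amide nitrogen and the quinoline nitrogen of 6 bind divalent palladium, and carboxylate-assisted concerted metalation–deprotonation of the C5–H on the amide face gives a five-membered palladacycle cis-fused to ring A; oxidative addition of 8 to an aryl complex of tetravalent palladium and C–C reductive elimination with retention then form the aryl–C5 bond, with AgOAc taking up iodide. The closest known reaction type is the 8-aminoquinoline-directed palladium-catalysed β-C(sp3)–H arylation of cyclic carboxamides with aryl iodides, which is established for oxolane and cyclobutane carboxamides and for methylene groups next to a ring oxygen. No ring of the target is closed in this step; the only ring formed is the transient palladacycle. The new stereocentre C5 (C2 of the target) is controlled by that palladacycle, because the aryl group can only be delivered syn to the C4 carboxamide, which with the cis C3 ester gives the all-cis triad. The step needs site selectivity among the C–H bonds and mono-arylation: the other β-hydrogen (C3–H) is tertiary and trans to the amide, the C2 hydrogens are γ, and after arylation the remaining C5–H is trans to the directing group.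

Step 7
Reactants: 9 methyl (3S,4R,5S)-5-Ar-4-(quinolin-8-ylcarbamoyl)oxolane-3-carboxylate
Product: 10 methyl (3S,4R,5S)-5-Ar-4-[(tert-butoxycarbonyl)(quinolin-8-yl)carbamoyl]oxolane-3-carboxylate
Conditions: Boc2O (3 equiv), DMAP (0.3 equiv), MeCN, 40 °C
Reagents that add atoms: di-tert-butyl dicarbonate, CC(C)(C)OC(=O)OC(=O)OC(C)(C)C
Why: DMAP-catalysed N-acylation of the secondary anilide twists the amide out of conjugation and turns the directing group into a leaving group (amide activation).

Step 8
Reactants: 10 N-Boc amide
Product: 13 (1S,5S,6S)-6-Ar-3,7-dioxabicyclo[3.3.0]octan-2-one (cis-fused γ-lactone; Ar endo), via aldehyde ester 11 (not isolated), via hydroxy ester 12 (not isolated)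
Conditions: NaBH4 (3 equiv), THF/EtOH 4:1, 0 °C to rt
Reagents that add atoms: none
Why: Borohydride should attack the activated acyl carbon of the N-acyl carbamate (reductive cleavage of an activated amide), the aldehyde 11 set free is reduced at once to 12, and the new primary alkoxide, held cis to the methyl ester, closes ring B by 5-exo-trig acyl substitution without touching a stereocentre.

Step 9
Reactants: 13 (1S,5S,6S)-6-Ar-3,7-dioxabicyclo[3.3.0]octan-2-one; 8 Ar–I
Product: 16 [(3S,4S,5S)-5-Ar-4-(hydroxymethyl)oxolan-3-yl](Ar)methanone, via aryllithium 14 (not isolated), via lithium hemiketal alkoxide 15 (not isolated)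
Conditions: 8 (1.15 equiv), t-BuLi (2.3 equiv), THF, −78 °C; then 13, −78 °C; aq. NH4Cl
Reagents that add atoms: none
Why: Iodine–lithium exchange gives 14, which should add only once to the lactone carbonyl because the cis-fused alkoxide 15 keeps the ketone masked until work-up (organolithium addition to a lactone); ring B is opened and no stereocentre is touched.

Step 10
Reactants: 16 [(3S,4S,5S)-5-Ar-4-(hydroxymethyl)oxolan-3-yl](Ar)methanone
Product: 17 (S)-[(3S,4S,5S)-5-Ar-4-(hydroxymethyl)oxolan-3-yl](Ar)methanol
Conditions: (R)-2-methyl-CBS-oxazaborolidine (1 equiv), BH3·SMe2 (2.5 equiv), THF, −20 °C; MeOH quench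
Reagents that add atoms: none
Why: In this Corey–Bakshi–Shibata reduction the (R)-oxazaborolidine, with the aryl group as the large substituent, should deliver hydride to the ketone face that gives the (S)-carbinol, so the new stereocentre is set by the catalyst under non-basic conditions that leave the α-carbon untouched.

Step 11
Reactants: 17 bis-silyl ether
Product: 18 4-[(2S,3S,4S)-4-[(S)-hydroxy(4-hydroxy-3-methoxyphenyl)methyl]-3-(hydroxymethyl)oxolan-2-yl]-2-methoxyphenol (target)
Conditions: Bu4NF (2.4 equiv), AcOH (2.4 equiv), THF, 0 °C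
Reagents that add atoms: none
Why: Fluoride cleaves both aryl silyl ethers through Si–F bond formation, and the acetic acid buffer protonates the phenoxides at once, so the benzylic ether and alcohol should not be exposed to free base.

**Compound list** (Ar = 3-methoxy-4-[tri(propan-2-yl)silyloxy]phenyl)
1 | furan-3,4-dicarboxylic acid | OC(=O)c1cocc1C(=O)O | starting material
2 | cis-oxolane-3,4-dicarboxylic acid (meso) | OC(=O)[C@@H]1COC[C@@H]1C(=O)O | intermediate
3 | cis-3a,4,6,6a-tetrahydrofuro[3,4-c]furan-1,3-dione (meso anhydride) | O=C3[C@@H]1COC[C@@H]1C(=O)O3 | intermediate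
4 | (3R,4S)-4-(methoxycarbonyl)oxolane-3-carboxylic acid | COC(=O)[C@@H]1COC[C@@H]1C(=O)O | intermediate
5 | quinolin-8-amine | Nc1cccc2cccnc12 | starting material
6 | methyl (3S,4R)-4-(quinolin-8-ylcarbamoyl)oxolane-3-carboxylate | COC(=O)[C@@H]1COC[C@@H]1C(=O)Nc1cccc2cccnc12 | intermediate
7 | 4-iodo-2-methoxyphenol | COc1cc(I)ccc1O | starting material
8 | (4-iodo-2-methoxyphenoxy)tri(propan-2-yl)silane | COc1cc(I)ccc1O[Si](C(C)C)(C(C)C)C(C)C | intermediate
9 | methyl (3S,4R,5S)-5-Ar-4-(quinolin-8-ylcarbamoyl)oxolane-3-carboxylate | COC(=O)[C@@H]1CO[C@H](c2ccc(O[Si](C(C)C)(C(C)C)C(C)C)c(OC)c2)[C@@H]1C(=O)Nc1cccc2cccnc12 | intermediate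
10 | methyl (3S,4R,5S)-5-Ar-4-[(tert-butoxycarbonyl)(quinolin-8-yl)carbamoyl]oxolane-3-carboxylate | COC(=O)[C@@H]1CO[C@H](c2ccc(O[Si](C(C)C)(C(C)C)C(C)C)c(OC)c2)[C@@H]1C(=O)N(C(=O)OC(C)(C)C)c1cccc2cccnc12 | intermediate
11 | methyl (3S,4R,5S)-5-Ar-4-formyloxolane-3-carboxylate | COC(=O)[C@@H]1CO[C@H](c2ccc(O[Si](C(C)C)(C(C)C)C(C)C)c(OC)c2)[C@@H]1C=O | intermediate
12 | methyl (3S,4S,5S)-5-Ar-4-(hydroxymethyl)oxolane-3-carboxylate | COC(=O)[C@@H]1CO[C@H](c2ccc(O[Si](C(C)C)(C(C)C)C(C)C)c(OC)c2)[C@@H]1CO | intermediate
13 | (1S,5S,6S)-6-Ar-3,7-dioxabicyclo[3.3.0]octan-2-one | O=C3[C@@H]2CO[C@H](c4ccc(O[Si](C(C)C)(C(C)C)C(C)C)c(OC)c4)[C@@H]2CO3 | intermediate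
14 | {3-methoxy-4-[tri(propan-2-yl)silyloxy]phenyl}lithium | [Li]c1ccc(O[Si](C(C)C)(C(C)C)C(C)C)c(OC)c1 | intermediate
15 | lithium (1S,5S,6S)-2,6-di-Ar-3,7-dioxabicyclo[3.3.0]octan-2-olate (C2 undefined) | COc1cc(C3(O[Li])[C@@H]2CO[C@H](c4ccc(O[Si](C(C)C)(C(C)C)C(C)C)c(OC)c4)[C@@H]2CO3)ccc1O[Si](C(C)C)(C(C)C)C(C)C | intermediate
16 | [(3S,4S,5S)-5-Ar-4-(hydroxymethyl)oxolan-3-yl](Ar)methanone | COc1cc(C(=O)[C@@H]2CO[C@H](c3ccc(O[Si](C(C)C)(C(C)C)C(C)C)c(OC)c3)[C@@H]2CO)ccc1O[Si](C(C)C)(C(C)C)C(C)C | intermediate
17 | (S)-[(3S,4S,5S)-5-Ar-4-(hydroxymethyl)oxolan-3-yl](Ar)methanol | COc1cc([C@@H](O)[C@@H]2CO[C@H](c3ccc(O[Si](C(C)C)(C(C)C)C(C)C)c(OC)c3)[C@@H]2CO)ccc1O[Si](C(C)C)(C(C)C)C(C)C | intermediate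
18 | 4-[(2S,3S,4S)-4-[(S)-hydroxy(4-hydroxy-3-methoxyphenyl)methyl]-3-(hydroxymethyl)oxolan-2-yl]-2-methoxyphenol | COc1cc([C@@H](O)[C@@H]2CO[C@H](c3ccc(O)c(OC)c3)[C@@H]2CO)ccc1O | target

**Step count and risks**
Total steps: 11. Longest linear sequence: 10 (steps 1–4 and 6–11; step 5 is a one-step branch).

Steps most likely to fail:

1. Step 6. Cyclopalladation at the oxygen-bearing methylene may be slower than reductive loss of iodine from 8 and than thermal epimerisation next to the ester, so that conversion stalls or the cis array erodes. The fallback makes the aryl–carbon bond by carbonyl addition and sets the stereocentre by hydride delivery to a bicyclic oxocarbenium ion. It sets out from aryl iodide 8 and comes back at lactone 13. (S)-Paraconic acid F1 (by salt resolution of the racemic acid) is converted with LiN(iPr)2 (2.2 equiv) into its dianion and hydroxymethylated with gaseous formaldehyde to the hydroxymethyl lactone acid F2. Heating with p-TsOH in toluene should equilibrate the lactone α-carbon and drain the cis isomer into the C2-symmetric cis-fused bislactone F3. Aryllithium 14 (from 8 and t-BuLi) should add once, at −78 °C, to one of the two homotopic lactone carbonyls to give the hemiketal F4. Et3SiH/BF3·OEt2 at −78 °C then reduces the derived oxocarbenium ion from the convex face of the bicycle, which places the aryl group on the concave face and gives 13.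

2. Step 10. Facial selectivity may be poor because the intrinsic Felkin–Anh preference of the α-branched ketone (hydride anti to the more substituted ring carbon) opposes the catalyst. The fallback brings in the second aryl group as the nucleophile instead of hydride, so that the same substrate bias works for the wanted isomer. It sets out from lactone 13 and comes back at target 18. Aminolysis of 13 with MeNH(OMe)·HCl/Me3Al gives the hydroxy Weinreb amide F5, and t-BuMe2SiCl/imidazole gives the silyl ether F6. iBu2AlH at −78 °C then gives the aldehyde F7, which is used at once. The arylmagnesium chloride F8 (from 8 and iPrMgCl·LiCl) adds at −78 °C anti to the more substituted ring carbon (Felkin–Anh), which with aryl as the incoming group should give the (S)-carbinol F9. Bu4NF/AcOH removes the three silyl groups to give 18.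

3. Step 8. Hydride may attack the carbamate carbonyl instead of the acyl carbon (returning amide 9), or the α-carbon may epimerise through the transient aldehyde. The fallback separates cleavage from reduction. It sets out from 10 and comes back at lactone 13. LiOH/H2O2 in THF/H2O at 0 °C cleaves the activated amide to the acid F10, and BH3·SMe2 reduces the acid selectively beside the methyl ester to hydroxy ester 12, which lactonises to 13.

**Further compounds**
F1 | step 6 | (3S)-5-oxooxolane-3-carboxylic acid ((S)-paraconic acid) | OC(=O)[C@@H]1COC(=O)C1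
F2 | step 6 | (3S)-4-(hydroxymethyl)-5-oxooxolane-3-carboxylic acid (C4 epimers) | OC(=O)[C@@H]1COC(=O)C1CO
F3 | step 6 | (1S,5S)-3,7-dioxabicyclo[3.3.0]octane-2,6-dione | O=C3[C@@H]2COC(=O)[C@@H]2CO3
F4 | step 6 | (1S,5S)-6-Ar-6-hydroxy-3,7-dioxabicyclo[3.3.0]octan-2-one (C6 undefined) | O=C3[C@@H]2COC(O)(c4ccc(O[Si](C(C)C)(C(C)C)C(C)C)c(OC)c4)[C@@H]2CO3
F5 | step 10 | (3S,4S,5S)-5-Ar-4-(hydroxymethyl)-N-methoxy-N-methyloxolane-3-carboxamide | CON(C)C(=O)[C@@H]1CO[C@H](c2ccc(O[Si](C(C)C)(C(C)C)C(C)C)c(OC)c2)[C@@H]1CO
F6 | step 10 | (3S,4S,5S)-5-Ar-4-[(tert-butyldimethylsilyloxy)methyl]-N-methoxy-N-methyloxolane-3-carboxamide | CON(C)C(=O)[C@@H]1CO[C@H](c2ccc(O[Si](C(C)C)(C(C)C)C(C)C)c(OC)c2)[C@@H]1CO[Si](C)(C)C(C)(C)C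
F7 | step 10 | (3S,4S,5S)-5-Ar-4-[(tert-butyldimethylsilyloxy)methyl]oxolane-3-carbaldehyde | O=C[C@@H]1CO[C@H](c2ccc(O[Si](C(C)C)(C(C)C)C(C)C)c(OC)c2)[C@@H]1CO[Si](C)(C)C(C)(C)C
F8 | step 10 | {3-methoxy-4-[tri(propan-2-yl)silyloxy]phenyl}magnesium chloride | Cl[Mg]c1ccc(O[Si](C(C)C)(C(C)C)C(C)C)c(OC)c1
F9 | step 10 | (S)-[(3S,4S,5S)-5-Ar-4-[(tert-butyldimethylsilyloxy)methyl]oxolan-3-yl](Ar)methanol | COc1cc([C@@H](O)[C@@H]2CO[C@H](c3ccc(O[Si](C(C)C)(C(C)C)C(C)C)c(OC)c3)[C@@H]2CO[Si](C)(C)C(C)(C)C)ccc1O[Si](C(C)C)(C(C)C)C(C)C
F10 | step 8 | (3R,4S,5S)-5-Ar-4-(methoxycarbonyl)oxolane-3-carboxylic acid | COC(=O)[C@@H]1CO[C@H](c2ccc(O[Si](C(C)C)(C(C)C)C(C)C)c(OC)c2)[C@@H]1C(=O)O
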